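**Assumption:** germacrane numbering of the target is used for every compound (ring C1–C10, lactone C11–C13 with C12 the carbonyl, C14 on C10, C15 on C4; the six-membered precursors carry ring atoms C3–C8). β is the face of the C7 side chain, so the target is 4β-OH, 5β-O, 6α-O, H7α, 8α-O, 9β-OH, 10β-Me (4R,5R,6S,7R,8R,9R,10R). The temporary C11 centre of amine adducts 19, 20, 22 and 23 is uncontrolled and left undefined.

## Retrosynthetic overview

1. Target 24 ⇐ dienolide 18 [(4Z,8E)-3-oxogermacra-4,8,11(13)-trien-12,6α-olide]: one double syn-dihydroxylation with the lactone methylene masked as its Me2NH adduct, one isobutyrate per diol, unmasking.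
2. 18 ⇐ cyclohexenol acid 15 in one operation: anionic oxy-Cope (C3–C8 broken, C1–C10 made; sets E-C8=C9 and C10), then desilylative lactonisation. The ten-membered carbocycle and the γ-lactone form together.
3. 15 ⇐ vinyl addition to ketone 13 ⇐ Pd-catalysed α′-propenylation of keto acid 9, with C8 set by kinetic protonation.
4. 9 ⇐ (S)-carvone 1: γ-hydroxylation (C6–O trans to C7), silylation, oxidation of the isopropenyl methyl to the acrylic acid (C12).
5. Ring order: the carvone ring (C3–C8) is sacrificial; carbocycle and lactone appear together in step 8; no ring is made afterwards.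

## Route

**Step 1**
Reactants: 1 (S)-(+)-carvone
Product: 3 linear trimethylsilyl dienol ether of carvone, via potassium dienolate 2 (not isolated)
Conditions: KOt-Bu, THF–DMPU, −78 → −20 °C; TMSCl, −78 °C
Reagents that add atoms: chlorotrimethylsilane, C[Si](C)(C)Cl
Why: Reversible γ-deprotonation by the alkoxide gives the thermodynamic through-conjugated dienolate, which is O-silylated (thermodynamic dienolate formation/O-silylation); C7 is not touched.

**Step 2**
Reactants: 3 linear trimethylsilyl dienol ether of carvone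
Product: 6 trans-4-hydroxycarvone, via silyl endoperoxide 4 (not isolated), via hydroperoxy enone 5 (not isolated)
Conditions: O2, TPP (cat.), hν, CH2Cl2, −78 °C; then MeOH, PPh3, −78 °C → rt
Reagents that add atoms: oxygen, O=O
Why: Singlet-oxygen [4+2] cycloaddition on the diene face anti to the C7 isopropenyl group, methanolysis of the silyl peroxyketal and phosphine reduction of the γ-hydroperoxide (vinylogous Rubottom-type γ-hydroxylation) set C6–O trans to C7.

**Step 3**
Reactants: 6 trans-4-hydroxycarvone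
Product: 7 6α-TBS ether of 6
Conditions: TBSCl, imidazole, DMF, rt
Reagents that add atoms: tert-butyldimethylsilyl chloride, CC(C)(C)[Si](C)(C)Cl
Why: Standard Corey silylation of the secondary allylic alcohol; no stereocentre changes.

**Step 4**
Reactants: 7 6α-TBS ether
Product: 8 allylic alcohol (C12–OH)
Conditions: SeO2 (0.5 equiv), t-BuOOH, CH2Cl2, 0 °C → rt
Reagents that add atoms: selenium dioxide, O=[Se]=O; tert-butyl hydroperoxide, CC(C)(C)OO
Why: Sharpless SeO2/TBHP allylic oxidation (ene reaction then [2,3]-shift) attacks only the electron-rich 1,1-disubstituted alkene and, by the CH3 > CH preference, its methyl group, the enone alkene being deactivated.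

**Step 5**
Reactants: 8 allylic alcohol
Product: 9 acrylic acid (keto acid)
Conditions: TEMPO (cat.), NaOCl (cat.), NaClO2, MeCN–phosphate buffer pH 6.7, 35 °C
Reagents that add atoms: sodium chlorite, [Na+].[O-]Cl=O
Why: TEMPO/hypochlorite oxidation to the enal and chlorite (Pinnick-type) oxidation in the same flask give the acid; silyl ether and enone are inert at this pH.

**Step 6**
Reactants: 9 keto acid; 10 (E)-1-bromoprop-1-ene
Product: 13 7,8-cis 8β-[(E)-propenyl] keto acid, via dilithium enolate 11 (not isolated), via propenylated enolate 12 (not isolated)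
Conditions: LiHMDS (3.3 equiv), THF, −78 °C; Pd2(dba)3 (2.5 mol%), Q-Phos (5 mol%), 10, rt; then −78 °C, AcOH
Reagents that add atoms: (E)-1-bromoprop-1-ene (10), C/C=C/Br
Why: Pd-catalysed ketone-enolate α-alkenylation (Buchwald–Hartwig-type enolate coupling) at C8, the only kinetically enolisable carbon while the carboxylate switches off the acrylate, keeps the E geometry; C8 is set at the end by kinetic protonation of enolate 12 anti to the neighbouring C7 side chain, giving the 7,8-cis ketone.

**Step 7**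
Reactants: 13 7,8-cis propenyl keto acid; 14 vinylmagnesium bromide
Product: 15 3α-vinyl-3β-hydroxy divinyl carbinol acid
Conditions: CeCl3, THF, −78 °C; aq. NH4Cl
Reagents that add atoms: vinylmagnesium bromide (14), C=C[Mg]Br
Why: Organocerium 1,2-addition (Imamoto conditions, which suppress enolisation and conjugate addition) comes from the α-face, opposite the two β-substituents on C7 and C8, so vinyl ends up trans to propenyl.

**Step 8**
Reactants: 15 divinyl carbinol acid
Product: 18 (4Z,8E)-3-oxogermacra-4,8,11(13)-trien-12,6α-olide, via keto acid silyl ether 16 (not isolated), via hydroxy keto acid 17 (not isolated)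
Conditions: KH (3 equiv), 18-crown-6, THF, 0 → 45 °C; AcOH, −78 °C; then HF·pyridine, THF, 0 °C → rt
Reagents that add atoms: none
Why: Anionic oxy-Cope rearrangement of the dipotassium alkoxide–carboxylate through the chair with both alkenyl groups pseudo-equatorial cleaves C3–C8 and forms C1–C10, giving the E-C8=C9 alkene and, by chirality transfer from C8 through the E-propenyl group (methyl pseudo-equatorial), the 10R centre; fluoride then removes the silyl group and the γ-hydroxy acid lactonises, so carbocycle and lactone form in the same operation.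

**Step 9**
Reactants: 18 dienolide
Product: 19 13-dimethylamino adduct of 18
Conditions: Me2NH (2 M in THF), rt
Reagents that add atoms: dimethylamine, CNC
Why: Reversible aza-Michael addition to the α-methylene lactone (the hindered trisubstituted enone does not react) masks it for osmylation; the new C11 centre is uncontrolled and disappears in step 12.

**Step 10**
Reactants: 19 amine adduct
Product: 20 4β,5β,8α,9β-tetraol
Conditions: OsO4 (10 mol%), NMO (3 equiv), citric acid, t-BuOH–H2O, rt
Reagents that add atoms: osmium tetroxide, O=[Os](=O)(=O)=O; N-methylmorpholine N-oxide, C[N+]1([O-])CCOCC1; water, O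
Why: Upjohn syn-dihydroxylation of both ring alkenes from the outer face of the macrocycle (at C4=C5 with H6 eclipsing the Z-alkene and the C6–C7 bond shielding the inner face; at C8=C9 in the conformer that keeps lactone carbon C11 outside and only the C10 methyl inside) gives 4R,5R,8R,9R.

**Step 11**
Reactants: 20 tetraol; 21 isobutyryl chloride
Product: 22 5,8-di-O-isobutyrate
Conditions: Me2SnCl2 (10 mol%), i-Pr2NEt, THF, 0 °C
Reagents that add atoms: isobutyryl chloride (21), CC(C)C(=O)Cl
Why: Tin-catalysed regioselective mono-acylation of 1,2-diols activates each vicinal diol once, placing one ester on secondary O5 (not tertiary O4) and one on O8, taken to be the more acidic and less encumbered hydroxyl of the 8,9-diol (O9 sits next to the C10 methyl branch); no stereocentre is affected.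

**Step 12**
Reactants: 22 di-O-isobutyrate
Product: 24 target CNP0396108.1, via ammonium iodide 23 (not isolated)
Conditions: MeI, THF, rt; then aq. NaHCO3, CH2Cl2, rt
Reagents that add atoms: none
Why: N-methylation and E1cB (Hofmann-type) loss of trimethylamine regenerate the α-methylene lactone under conditions that leave the esters, the α-ketol and all seven stereocentres untouched.

## Compound list

1 | (S)-(+)-carvone, (5S)-2-methyl-5-(prop-1-en-2-yl)cyclohex-2-en-1-one | CC1=CC[C@H](C(C)=C)CC1=O | starting material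
2 | potassium 2-methyl-5-(prop-1-en-2-yl)cyclohexa-1,3-dien-1-olate (linear dienolate of 1, C7 unchanged) | CC1=C([O-])C[C@@H](C(C)=C)C=C1.[K+] | intermediate
3 | trimethylsilyl ether of 2 (3-silyloxy-3,5-diene) | CC1=C(O[Si](C)(C)C)C[C@@H](C(C)=C)C=C1 | intermediate
4 | 3-(trimethylsilyloxy)-3,6-endoperoxide (2,3-dioxabicyclo[2.2.2]oct-5-ene, peroxide bridge anti to isopropenyl) | CC1=C[C@H]2OO[C@]1(O[Si](C)(C)C)C[C@H]2C(C)=C | intermediate
5 | trans-4-hydroperoxycarvone (6α-OOH) | CC1=C[C@@H](OO)[C@H](C(C)=C)CC1=O | intermediate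
6 | trans-4-hydroxycarvone, (4R,5S)-4-hydroxy-2-methyl-5-(prop-1-en-2-yl)cyclohex-2-en-1-one (6α-OH, trans to isopropenyl) | CC1=C[C@@H](O)[C@H](C(C)=C)CC1=O | intermediate
7 | 6α-tert-butyldimethylsilyl ether of 6 | CC1=C[C@@H](O[Si](C)(C)C(C)(C)C)[C@H](C(C)=C)CC1=O | intermediate
8 | 6α-(TBSO)-7β-(3-hydroxyprop-1-en-2-yl)-4-methylcyclohex-4-en-3-one (6,7-trans) | CC1=C[C@@H](O[Si](C)(C)C(C)(C)C)[C@H](C(=C)CO)CC1=O | intermediate
9 | 2-[6α-(TBSO)-4-methyl-3-oxocyclohex-4-en-7β-yl]prop-2-enoic acid (6,7-trans) | CC1=C[C@@H](O[Si](C)(C)C(C)(C)C)[C@H](C(=C)C(=O)O)CC1=O | intermediate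
10 | (E)-1-bromoprop-1-ene | C/C=C/Br | starting material
11 | dilithium C3/C8-enolate carboxylate of 9 | CC1=C[C@@H](O[Si](C)(C)C(C)(C)C)[C@H](C(=C)C(=O)[O-])C=C1[O-].[Li+].[Li+] | intermediate
12 | dilithium C3/C8-enolate carboxylate carrying the 8-[(E)-propenyl] group | CC1=C[C@@H](O[Si](C)(C)C(C)(C)C)[C@H](C(=C)C(=O)[O-])C(/C=C/C)=C1[O-].[Li+].[Li+] | intermediate
13 | 2-[6α-(TBSO)-4-methyl-3-oxo-8β-[(E)-prop-1-enyl]cyclohex-4-en-7β-yl]prop-2-enoic acid (6,7-trans, 7,8-cis) | CC1=C[C@@H](O[Si](C)(C)C(C)(C)C)[C@H](C(=C)C(=O)O)[C@H](/C=C/C)C1=O | intermediate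
14 | vinylmagnesium bromide | C=C[Mg]Br | starting material
15 | 2-[6α-(TBSO)-3β-hydroxy-4-methyl-8β-[(E)-prop-1-enyl]-3α-vinylcyclohex-4-en-7β-yl]prop-2-enoic acid (vinyl trans to propenyl) | CC1=C[C@@H](O[Si](C)(C)C(C)(C)C)[C@H](C(=C)C(=O)O)[C@H](/C=C/C)[C@@]1(O)C=C | intermediate
16 | (4Z,8E)-6α-(TBSO)-3-oxogermacra-4,8,11(13)-trien-12-oic acid (H7α, 10β-Me) | C1C(=O)/C(C)=C\[C@@H](O[Si](C)(C)C(C)(C)C)[C@H](C(=C)C(=O)O)/C=C/[C@H](C)C1 | intermediate
17 | (4Z,8E)-6α-hydroxy-3-oxogermacra-4,8,11(13)-trien-12-oic acid | C1C(=O)/C(C)=C\[C@@H](O)[C@H](C(=C)C(=O)O)/C=C/[C@H](C)C1 | intermediate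
18 | (4Z,8E)-3-oxogermacra-4,8,11(13)-trien-12,6α-olide (trans-fused lactone, H6β, H7α, 10β-Me) | C1C(=O)/C(C)=C\[C@H]2OC(=O)C(=C)[C@@H]2/C=C/[C@H](C)C1 | intermediate
19 | 13-(dimethylamino)-11,13-dihydro derivative of 18 | C1C(=O)/C(C)=C\[C@H]2OC(=O)C(CN(C)C)[C@@H]2/C=C/[C@H](C)C1 | intermediate
20 | 13-(dimethylamino)-4β,5β,8α,9β-tetrahydroxy-3-oxogermacran-12,6α-olide | CN(C)CC1C(=O)O[C@H]2[C@H]1[C@@H](O)[C@H](O)[C@H](C)CCC(=O)[C@](C)(O)[C@@H]2O | intermediate
21 | isobutyryl chloride | CC(C)C(=O)Cl | starting material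
22 | 5,8-di-O-isobutyryl derivative of 20 | CN(C)CC1C(=O)O[C@H]2[C@H]1[C@@H](OC(=O)C(C)C)[C@H](O)[C@H](C)CCC(=O)[C@](C)(O)[C@@H]2OC(=O)C(C)C | intermediate
23 | 13-(trimethylammonio) iodide of 22 | C[N+](C)(C)CC1C(=O)O[C@H]2[C@H]1[C@@H](OC(=O)C(C)C)[C@H](O)[C@H](C)CCC(=O)[C@](C)(O)[C@@H]2OC(=O)C(C)C.[I-] | intermediate
24 | CNP0396108.1, 4β,9β-dihydroxy-5β,8α-bis(isobutyryloxy)-3-oxogermacr-11(13)-en-12,6α-olide (4R,5R,6S,7R,8R,9R,10R) | C=C1C(=O)O[C@H]2[C@H]1[C@@H](OC(=O)C(C)C)[C@H](O)[C@H](C)CCC(=O)[C@](C)(O)[C@@H]2OC(=O)C(C)C | target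

## Step count and risks

Total step count: 12. Longest linear sequence: 12 steps (fully linear from 1).

**Step 6.** The Pd coupling on an enolate–carboxylate dianion may stall, or the coupling may go at the γ-carbon. The fallback makes the C8–C9 bond by classical alkylation and then moves the alkene. From 9, LDA (2.2 equiv) and allyl bromide at −78 °C alkylate C8 anti to the C7 side chain to give the 7,8-trans 8-allyl keto acid F1. A one-position alkene migration with a cationic iridium hydride ([Ir(cod)(PMePh2)2]PF6, H2-activated, THF) gives the 7,8-trans 8-[(E)-propenyl] keto acid F2. Re-enolisation of F2 (LiHMDS, −78 °C) and quench with 2,6-di-tert-butylphenol inverts C8 and returns to the route at compound 13.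

**Step 8.** The dianionic rearrangement may fail through insolubility of the dipotassium salt or alkoxide attack on the acrylate. It also needs the ring to flip so that vinyl and propenyl become pseudo-equatorial. The fallback keeps C12 at the alcohol level through the ring expansion and closes the lactone by oxidation afterwards. From 8, TBSCl/imidazole gives the bis-silyl ether F3. The step 6 coupling and protonation give the 7,8-cis propenyl ketone F4. CeCl3/vinylmagnesium bromide gives the divinyl carbinol F5. KH/18-crown-6 in THF gives the ten-membered bis-silyl dienone F6. TBAF gives the diol F7. TEMPO/PhI(OAc)2 then oxidises the primary allylic alcohol through the lactol to the lactone and rejoins the route at compound 18.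

**Step 11.** The preference for O8 over O9 is the weakest argument in the route; the acylation may pick O9. The fallback replaces direct selection by temporary protection. From 20, TESCl (1 equiv) and 2,6-lutidine at −40 °C cap the hydroxyl that reacts first (O9) to give the 9-O-triethylsilyl ether F8. Isobutyric anhydride/DMAP then esterifies the two remaining secondary hydroxyls (O5 and O8; tertiary O4 is inert) to give the silyl bis-ester F9. HF·pyridine removes the silyl group and returns to the route at compound 22.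

## Further compounds

F1 | step 6 | 7,8-trans 8α-allyl keto acid | CC1=C[C@@H](O[Si](C)(C)C(C)(C)C)[C@H](C(=C)C(=O)O)[C@@H](CC=C)C1=O
F2 | step 6 | 7,8-trans 8α-[(E)-prop-1-enyl] keto acid | CC1=C[C@@H](O[Si](C)(C)C(C)(C)C)[C@H](C(=C)C(=O)O)[C@@H](/C=C/C)C1=O
F3 | step 8 | 6,12-bis-TBS ether of 8 | CC1=C[C@@H](O[Si](C)(C)C(C)(C)C)[C@H](C(=C)CO[Si](C)(C)C(C)(C)C)CC1=O
F4 | step 8 | 7,8-cis 8β-[(E)-prop-1-enyl] bis-silyl ketone | CC1=C[C@@H](O[Si](C)(C)C(C)(C)C)[C@H](C(=C)CO[Si](C)(C)C(C)(C)C)[C@H](/C=C/C)C1=O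
F5 | step 8 | 3α-vinyl-3β-hydroxy bis-silyl divinyl carbinol | CC1=C[C@@H](O[Si](C)(C)C(C)(C)C)[C@H](C(=C)CO[Si](C)(C)C(C)(C)C)[C@H](/C=C/C)[C@@]1(O)C=C
F6 | step 8 | (4Z,8E)-6α,12-bis(TBSO)germacra-4,8,11(13)-trien-3-one | C1C(=O)/C(C)=C\[C@@H](O[Si](C)(C)C(C)(C)C)[C@H](C(=C)CO[Si](C)(C)C(C)(C)C)/C=C/[C@H](C)C1
F7 | step 8 | (4Z,8E)-6α,12-dihydroxygermacra-4,8,11(13)-trien-3-one | C1C(=O)/C(C)=C\[C@@H](O)[C@H](C(=C)CO)/C=C/[C@H](C)C1
F8 | step 11 | 9-O-triethylsilyl ether of 20 | CN(C)CC1C(=O)O[C@H]2[C@H]1[C@@H](O)[C@H](O[Si](CC)(CC)CC)[C@H](C)CCC(=O)[C@](C)(O)[C@@H]2O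
F9 | step 11 | 9-O-triethylsilyl 5,8-di-O-isobutyrate | CN(C)CC1C(=O)O[C@H]2[C@H]1[C@@H](OC(=O)C(C)C)[C@H](O[Si](CC)(CC)CC)[C@H](C)CCC(=O)[C@](C)(O)[C@@H]2OC(=O)C(C)C
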